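Each left-handed product made takes one left-handed substrate and one partner, so the left-handed substrate lost counts, within the scatter, the product made and the partner turned into it. Partner going to dormant form is not in this count.

| setting | Friday's | Saturday's | Sunday's | flask |
|---|---|---|---|---|
| left-handed substrate | 0.39 M | 1.6 M | 0.78 M | 0.78 M |
| right-handed substrate | 0.39 M | 1.6 M | 0.78 M | 0.78 M |
| partner | 0.624 M | 0.624 M | 1.2 M | 0.624 M |
| free catalyst | 7.8 mM | 7.8 mM | 7.8 mM | 7.8 mM |
| remark | run made earlier | run made earlier | run made earlier |  |
| time |  |  |  | 8.0 min |

| run | time / min | left-handed substrate / % | right-handed substrate / % |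
|---|---|---|---|
| Friday's | 1.00 | 40.5 | 49.5 |
| Friday's | 3.00 | 29.1 | 50.5 |
| Friday's | 5.00 | 23.0 | 49.1 |
| Friday's | 8.00 | 15.9 | 49.8 |
| Saturday's | 1.00 | 47.5 | 49.9 |
| Saturday's | 3.00 | 40.1 | 51.0 |
| Saturday's | 5.00 | 38.8 | 50.7 |
| Saturday's | 8.00 | 35.1 | 49.4 |
| Sunday's | 0.667 | 40.6 | 49.7 |
| Sunday's | 1.33 | 36.6 | 50.2 |
| Sunday's | 3.00 | 25.5 | 48.9 |
| Sunday's | 8.00 | 11.2 | 49.5 |

(readings scatter by 1 percentage point)

- free catalyst is single-handed; left-handed substrate and right-handed substrate are mirror images of each other, charged as a racemate, each of them at the stated concentration
- the numbers in the tables scatter by 1 percentage point (one standard deviation)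
- on the list of suspects stand: free catalyst + left-handed substrate <-> catalyst intermediate A; free catalyst + right-handed substrate <-> catalyst intermediate B; partner + catalyst intermediate A -> free catalyst + left-handed product; partner + catalyst intermediate B -> free catalyst + right-handed product; partner <-> dormant form; free catalyst -> spent catalyst; 2 free catalyst <-> resting dimer
- an excess is the difference of the two amounts in percent of their sum
- an excess is below zero if the other one leads

1. part of the left-handed substrate and right-handed substrate charged together that has reacted at 8.0 min
2. excess of left-handed product over right-handed product in the product at 8.0 min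
3. excess of right-handed substrate over left-handed substrate among what is left of the two at 8.0 min

Sunday's right-handed substrate still reads 49.5% at 8.00 min, so we count the left-handed side. In the flask partner is the limiting reagent, 0.624 M against 0.78 M. We set two times side by side: the run, t = 8.0 min, and the partner time τ, one over a pseudo-first-order constant κ of partner turning into product, an effective constant read from left-handed substrate lost.

First round: the whole of Sunday's run gives κ = 0.0877 min⁻¹. For the flask this reckons 0.315 M of product and 0.465 M of left-handed substrate kept. But Sunday's run went down to 0.175 M, below that.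

Second round: we stop Sunday's run at 3.00 min, where left-handed substrate reads 0.398 M. Product made is 0.382 M, so κ = 0.128 min⁻¹ and τ = 7.82 min. The flask has t/τ = 1.02. We take the part of its partner turned into product as one minus exp(−t/τ), which gives 0.400 M of product and leaves 0.380 M of left-handed substrate, close to that window's end. Our c is 25.6%.

The forecast gives 24.4%, 100% and 32.2%, holding that “The rate is about first order in partner”. Its c is lower than ours.

The flask gives 24.4%, 98.9% and 31.5%, so the forecast stands. In the flask, partner ends at 23% of its charge, less than left-handed substrate at 52%. At 4.00 min, τ gives 16.0% of left-handed product; the flask holds 17.2%.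

    free catalyst + left-handed substrate ⇌ catalyst intermediate A (K = 4.00 M⁻¹, k = 40.2 M⁻¹ s⁻¹)
    free catalyst + right-handed substrate ⇌ catalyst intermediate B (K = 1.42 M⁻¹, k = 26.8 M⁻¹ s⁻¹)
    partner + catalyst intermediate A → free catalyst + left-handed product (k = 0.778 M⁻¹ s⁻¹)
    partner + catalyst intermediate B → free catalyst + right-handed product (k = 0.00886 M⁻¹ s⁻¹)
    partner ⇌ dormant form (K = 29.6, k = 6.80 × 10⁻⁴ s⁻¹)
    free catalyst → spent catalyst (k = 2.34 × 10⁻⁶ s⁻¹)
    2 free catalyst ⇌ resting dimer, settled at all times (K = 401 M⁻¹)

With 0.16 M of partner, τ gives 6.57% reacted; that neighbour flask computes to 7.13%.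

The data were computed from invented constants, and the scatter is random.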